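The route rests on cutting, in cyclopentanone ring E, the bond between the isopropenyl-bearing methine and the α-methine of the bridging ketone. These atoms make up a 3-isopropenylcyclopentanone, the retron of a 5-exo Tsuji–Trost enolate alkylation. In one operation the key step closes ring E, sets both methine stereocentres and turns a linear allylic carbonate into the isopropenyl group. Its precursor is the tetracycle of hydroquinone A, indane ring B, methylcyclohexene C and cyclohexane-1,4-dione D, carrying the C5 chain on the quaternary carbon common to B, C and D. Rings C and D come from an asymmetric quinone Diels–Alder reaction steered by a traceless methoxy group, ring B from an enol-to-quinone Michael addition.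

Key step: step 8

Assumption: the titanium complex of (R,R)-TADDOL is taken to leave open the quinone face that leads to 10; the ligand antipode, also commercial, would be used if the sense of induction were opposite.

Step 1
Reactants: 1 2-methylprop-2-en-1-ol
Product: 2 methyl 2-methylprop-2-enyl carbonate
Conditions: ClCO2Me, pyridine, CH2Cl2, 0 °C → rt
Reagents that add atoms: methyl chloroformate COC(=O)Cl
Why: Acylation of a primary alcohol with a chloroformate gives the mixed carbonate that later serves as the allylic leaving group; no stereocentre is involved.

Step 2
Reactants: 2 methyl 2-methylprop-2-enyl carbonate; 3 2-allyl-6-methoxyphenol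
Product: 4 (E)-4-(2-hydroxy-3-methoxyphenyl)-2-methylbut-2-enyl methyl carbonate
Conditions: second-generation Hoveyda–Grubbs catalyst (5 mol %), 2 (3 equiv), CH2Cl2, 40 °C
Reagents that add atoms: none
Why: Olefin cross-metathesis of a terminal allylarene with an excess of a 1,1-disubstituted olefin should favour the cross product as the (E)-trisubstituted alkene, and this geometry is in any case erased later in the π-allyl complex.

Step 3
Reactants: 4 (E)-4-(2-hydroxy-3-methoxyphenyl)-2-methylbut-2-enyl methyl carbonate
Product: 5 2-methoxy-6-[(E)-4-(methoxycarbonyloxy)-3-methylbut-2-enyl]-1,4-benzoquinone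
Conditions: Co(salen) (10 mol %), O2 (1 atm), MeCN, rt
Reagents that add atoms: dioxygen O=O
Why: Cobalt–salen-catalysed aerobic oxidation of a 2,6-disubstituted phenol to the para-quinone is the usual entry to 2-methoxy-6-alkylbenzoquinones and should leave the carbonate and alkene untouched.

Step 4
Reactants: 6 2,5-dimethoxybenzaldehyde; 7 diethyl (2-methylprop-2-enyl)phosphonate
Product: 9 1,4-dimethoxy-2-[(1E)-3-methylbuta-1,3-dienyl]benzene, via lithiated phosphonate 8 (not isolated)
Conditions: n-BuLi, THF, −78 °C; then 6, −78 °C → rt
Reagents that add atoms: none
Why: Horner–Wadsworth–Emmons olefination through the α-carbon of the lithiated allylic phosphonate should give the (E)-1-aryl diene.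

Step 5
Reactants: 5 2-methoxy-6-[(E)-4-(methoxycarbonyloxy)-3-methylbut-2-enyl]-1,4-benzoquinone; 9 1,4-dimethoxy-2-[(1E)-3-methylbuta-1,3-dienyl]benzene
Product: 10 (4aS,5R,8aR)-5-(2,5-dimethoxyphenyl)-3-methoxy-4a-[(E)-4-(methoxycarbonyloxy)-3-methylbut-2-enyl]-7-methyl-4a,5,8,8a-tetrahydronaphthalene-1,4-dione (cis ring fusion; aryl cis to both ring carbonyl carbons)
Conditions: TiCl2(OiPr)2 (20 mol %), (R,R)-TADDOL (22 mol %), 4 Å molecular sieves, toluene, −40 → −20 °C
Reagents that add atoms: none
Why: In this asymmetric Lewis-acid-catalysed quinone Diels–Alder reaction the methoxy group deactivates its own double bond so the diene adds to the alkyl-bearing one, chelation of the chiral titanium TADDOLate by the methoxy oxygen and the neighbouring carbonyl makes the unsubstituted carbon the electrophilic end (it takes the CH2 terminus of the diene) and shields one quinone face, and the endo transition state of the (E)-diene places the aryl group cis to both carbonyl carbons, which fixes the quaternary carbon, the ring-fusion CH and the benzylic CH together.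

Step 6
Reactants: 10 Diels–Alder adduct
Product: 12 tetracyclic hydroquinone of rings A–D (ring D still a methoxy-enedione), via ring-A quinone 11 (not isolated)
Conditions: (NH4)2Ce(NO3)6 (2.2 equiv), MeCN–H2O, 0 °C; extraction; CF3CO2H (20 mol %), CH2Cl2 (0.005 M), 0 °C → rt
Reagents that add atoms: water O
Why: Oxidative demethylation of the 1,4-dimethoxyarene is followed by an acid-catalysed intramolecular Michael addition of a ketone enol to the quinone (a 5-endo closure of the kind seen when dopaquinone cyclises), in which the ring-fusion CH is the only enolisable position of the methoxy-enedione, can reach only the quinone carbon next to the benzylic substituent and only from the face on which that substituent stands, and tautomerisation to the hydroquinone makes the closure irreversible and sets the second quaternary centre.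

Step 7
Reactants: 12 tetracyclic hydroquinone (methoxy-enedione ring D)
Product: 13 tetracyclic hydroquinone of rings A–D with cyclohexane-1,4-dione ring D
Conditions: SmI2 (4.4 equiv), THF–MeOH, −78 → 0 °C
Reagents that add atoms: none
Why: Samarium diiodide should first reduce the ene-dione to the saturated 1,4-diketone and then cleave the methoxy group, now alpha to a ketone (reduction of α-heterosubstituted ketones; β-elimination of methanol and renewed reduction leads to the same product), while the allylic carbonate, alkenes and hydroquinone are inert and no stereocentre is touched.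

Step 8
Reactants: 13 tetracyclic hydroquinone (cyclohexane-1,4-dione ring D)
Product: 15 CNP0287617.1 (target), via trilithium enolate 14 (not isolated)
Conditions: LiN(SiMe3)2 (3.1 equiv), LiCl, THF, −78 → 0 °C; Pd(PPh3)4 (5 mol %), 0 °C → rt; 1 M HCl
Reagents that add atoms: none
Why: The base makes the bis-phenoxide and, reversibly, the ketone enolates, zerovalent palladium ionises the allylic carbonate to a π-allyl complex (loss of CO2 and methoxide), and the enolate carbon alpha to the ketone beside the quaternary centre attacks the internal allyl terminus anti to the metal, so the double bond moves outward and becomes the isopropenyl group. The closest known reaction type is the Tsuji–Trost cyclisation of 3-oxoalk-6-enyl carbonates or ethers to 3-vinylcyclopentanones, run here on a preformed lithium enolate. Ring E closes in the 5-exo-trig mode at the allyl unit with the enolate double bond inside the new ring, which is easy here because the chain stands axial on ring D directly above the enolate carbon. The α-methine is set by the quaternary carbon, since the tether reaches only that face of ring D. The isopropenyl-bearing methine is set by the rotamer of the allyl unit: turned outward (exo, on the side of the enolate oxygen and its lithium) it eclipses only a C–H bond and keeps cation and anion close, turned inward it would eclipse the ring-D CH2 and lie over the second carbonyl, and because the CH2 terminus lets the two π-allyl faces interconvert, all material can drain through the exo path, whereas a concerted ene closure onto an ene-dione would be forced into the inward rotamer and give the wrong epimer. The step needs C- over O-allylation, a five- over a seven-membered ring and the enolate beside the quaternary centre over the other one: O-allyl products re-ionise, terminal attack would build a strained bridged seven-membered ring, and the other enolate could only close a bicyclo[2.2.2]octane through a boat, so the equilibrating enolates are consumed through the wanted one.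

Compound list
1 | 2-methylprop-2-en-1-ol | C=C(C)CO | starting material
2 | methyl 2-methylprop-2-enyl carbonate | C=C(C)COC(=O)OC | intermediate
3 | 2-allyl-6-methoxyphenol | C=CCc1cccc(OC)c1O | starting material
4 | (E)-4-(2-hydroxy-3-methoxyphenyl)-2-methylbut-2-enyl methyl carbonate | COC(=O)OC/C(C)=C/Cc1cccc(OC)c1O | intermediate
5 | 2-methoxy-6-[(E)-4-(methoxycarbonyloxy)-3-methylbut-2-enyl]-1,4-benzoquinone | COC(=O)OC/C(C)=C/CC1=CC(=O)C=C(OC)C1=O | intermediate
6 | 2,5-dimethoxybenzaldehyde | COc1ccc(OC)c(C=O)c1 | starting material
7 | diethyl (2-methylprop-2-enyl)phosphonate | C=C(C)CP(=O)(OCC)OCC | starting material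
8 | α-lithiated diethyl (2-methylprop-2-enyl)phosphonate | [Li+].C=C(C)[CH-]P(=O)(OCC)OCC | intermediate
9 | 1,4-dimethoxy-2-[(1E)-3-methylbuta-1,3-dienyl]benzene | C=C(C)/C=C/c1cc(OC)ccc1OC | intermediate
10 | (4aS,5R,8aR) endo Diels–Alder adduct, cis-fused, aryl cis to both ring carbonyl carbons | COC(=O)OC/C(C)=C/C[C@@]12C(=O)C(OC)=CC(=O)[C@@H]1CC(C)=C[C@@H]2c1cc(OC)ccc1OC | intermediate
11 | the same adduct with ring A as a 1,4-benzoquinon-2-yl group | COC(=O)OC/C(C)=C/C[C@@]12C(=O)C(OC)=CC(=O)[C@@H]1CC(C)=C[C@@H]2C1=CC(=O)C=CC1=O | intermediate
12 | tetracyclic hydroquinone, rings A–D, new aryl bond on the former ring-fusion carbon, ring D a methoxy-enedione | COC(=O)OC/C(C)=C/C[C@@]23C(=O)C(OC)=CC(=O)[C@@]21CC(C)=C[C@@H]3c2c(O)ccc(O)c21 | intermediate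
13 | tetracyclic hydroquinone, rings A–D, ring D a cyclohexane-1,4-dione, allylic carbonate chain on the quaternary carbon | COC(=O)OC/C(C)=C/C[C@@]23C(=O)CCC(=O)[C@@]21CC(C)=C[C@@H]3c2c(O)ccc(O)c21 | intermediate
14 | trilithium salt of 13 (bis-phenoxide, enolate of the ketone beside the quaternary carbon) | [Li+].[Li+].[Li+].COC(=O)OC/C(C)=C/C[C@@]23C([O-])=CCC(=O)[C@@]21CC(C)=C[C@@H]3c2c([O-])ccc([O-])c21 | intermediate
15 | CNP0287617.1; benzylic CH (R), quaternary carbon of rings B, C, D, E (S), aryl-bearing quaternary carbon (R), α-methine (R), isopropenyl methine (S, exo, syn to the bridging ketone) | C=C(C)[C@H]1C[C@@]23C(=O)[C@@H]1CC(=O)[C@@]21CC(C)=C[C@@H]3c2c(O)ccc(O)c21 | target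

Total step count: 8. Longest linear sequence: 7 (steps 1, 2, 3, 5, 6, 7, 8).

Steps most likely to fail

Step 5. What may go wrong is poor facial selectivity of the catalyst, sluggish addition to the trisubstituted double bond, or cationic oligomerisation of the electron-rich diene. The fallback replaces the chiral catalyst with a covalent auxiliary. It sets out from 5. Acid-catalysed alkoxy exchange of the vinylogous ester with 8-phenylmenthol of the handedness required for 10 (cat. TsOH, toluene, removal of methanol) would give the 8-phenylmenthyloxy quinone F1. A TiCl4-chelated Diels–Alder reaction with 9, in which the cumyl phenyl ring stacks over one quinone face, would give the auxiliary-bearing adduct F2, purified as one diastereomer. Exchange back with methanol (cat. TsOH) returns the auxiliary and rejoins the route at 10.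

Step 6. What may go wrong is tautomerisation of the ring-A quinone by loss of the benzylic hydrogen, slow enolisation of the vinylogous ester, or redox exchange between product hydroquinone and unreacted quinone. The fallback is a Mukaiyama–Michael addition through a discrete silyl dienol ether. It sets out from 11, which is isolated and treated with TBSOTf and 2,6-lutidine (CH2Cl2, −78 °C). The more basic vinylogous-ester carbonyl is silylated and loses the ring-fusion hydrogen to give the silyl dienol ether F3, which adds to the silyl-activated quinone. The phenols are capped in the same flask, which stops redox exchange, to give the bis(tert-butyldimethylsilyl) ether F4. HF·pyridine then rejoins the route at 12.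

Step 8. What may go wrong is β-hydride loss from the π-allyl complex to a diene, closure through the other enolate, insufficient exo preference, or air oxidation of the polyanion. The fallback is a metal-free cationic cyclisation of a silyl enol ether. It sets out from 13. Me3SiOTf and Et3N would give the tetrakis(trimethylsilyl) derivative F5, with both ketones as silyl enol ethers and both phenols capped. A catalytic Lewis acid (Me3SiOTf or ZnBr2, CH2Cl2, −78 °C) ionises the allylic carbonate, and the silyl enol ether beside the quaternary carbon traps the allyl cation at its internal end to give the tris(trimethylsilyl) pentacycle F6. K2CO3 in methanol removes the silyl groups and arrives at 15.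

Further compounds
F1 | step 5 | 2-(8-phenylmenthyloxy)-6-[(E)-4-(methoxycarbonyloxy)-3-methylbut-2-enyl]-1,4-benzoquinone (the auxiliary, a single enantiomer, is drawn without stereodescriptors here and in F2) | COC(=O)OC/C(C)=C/CC1=CC(=O)C=C(OC2CC(C)CCC2C(C)(C)c2ccccc2)C1=O
F2 | step 5 | endo Diels–Alder adduct as 10 with 8-phenylmenthyloxy in place of methoxy | COC(=O)OC/C(C)=C/C[C@@]12C(=O)C(OC3CC(C)CCC3C(C)(C)c3ccccc3)=CC(=O)[C@@H]1CC(C)=C[C@@H]2c1cc(OC)ccc1OC
F3 | step 6 | tert-butyldimethylsilyl dienol ether of 11 | COC(=O)OC/C(C)=C/C[C@@]12C(=O)C(OC)=CC(O[Si](C)(C)C(C)(C)C)=C1CC(C)=C[C@@H]2C1=CC(=O)C=CC1=O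
F4 | step 6 | bis(tert-butyldimethylsilyl) ether of 12 | COC(=O)OC/C(C)=C/C[C@@]23C(=O)C(OC)=CC(=O)[C@@]21CC(C)=C[C@@H]3c2c(O[Si](C)(C)C(C)(C)C)ccc(O[Si](C)(C)C(C)(C)C)c21
F5 | step 8 | tetrakis(trimethylsilyl) derivative of 13 | COC(=O)OC/C(C)=C/C[C@@]23C(O[Si](C)(C)C)=CC=C(O[Si](C)(C)C)[C@@]21CC(C)=C[C@@H]3c2c(O[Si](C)(C)C)ccc(O[Si](C)(C)C)c21
F6 | step 8 | tris(trimethylsilyl) derivative of 15 (one silyl enol ether, two aryl silyl ethers) | C=C(C)[C@H]1C[C@@]23C(=O)[C@@H]1C=C(O[Si](C)(C)C)[C@@]21CC(C)=C[C@@H]3c2c(O[Si](C)(C)C)ccc(O[Si](C)(C)C)c21
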